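(The data are calculated from invented constants; noise was put on by code.)

A small charge of nucleophile gave little: in the south-west run, at 0.18 equiv, target read 6.3% at 12.0 min, with 80.2% of the electrophile still there.

| setting | south-west | north-west | Thursday's | Monday's | Friday's | Saturday's |
|---|---|---|---|---|---|---|
| electrophile | 20 mM | 20 mM | 20 mM | 20 mM | 20 mM | 20 mM |
| nucleophile | 0.18 equiv | 7.1 equiv | 0.300 equiv | 1.00 equiv | 2.50 equiv | 8.00 equiv |
| protic impurity | 2 mM | 2 mM | 2.00 mM | 2.00 mM | 2.00 mM | 2.00 mM |
| remark | run made earlier | run made earlier |  |  |  |  |
| time |  |  | 25 min | 25 min | 25 min | 25 min |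

| run | time / min | target / % | electrophile / % |
|---|---|---|---|
| south-west | 2.50 | 2.9 | 91.2 |
| south-west | 5.00 | 4.6 | 85.3 |
| south-west | 8.00 | 5.0 | 83.8 |
| south-west | 10.0 | 4.7 | 81.6 |
| south-west | 12.0 | 6.3 | 80.2 |
| north-west | 1.00 | 46.3 | 49.8 |
| north-west | 2.00 | 62.4 | 25.8 |
| north-west | 4.00 | 66.8 | 8.0 |
| north-west | 6.00 | 60.7 | 3.2 |
| north-west | 12.0 | 37.8 | 0.4 |

(scatter of a reading: 0.5 percentage points)

- the earlier runs were read with a standard deviation of 0.5 percentage points
- candidate steps: electrophile + protic impurity -> quenched substrate; nucleophile + acid set free <-> protonated nucleophile; target -> over-reaction product; electrophile + nucleophile -> acid set free + target; target <-> isomer of the product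
- "hardly changes" means that all values lie within two and a half points (for a concentration: within two and a half percent of the largest)

1. [target] at the end for Thursday's, Monday's, Friday's, Saturday's, in this order
2. the course of these numbers from the first flask to the last (falls, then rises / falls all the way / rises all the way / hardly changes / rises, then falls)

So the lean flasks should gain as the charge grows. But the north-west run, at 7.1 equiv, read 66.8% at 4.00 min and then lost target. By 6.00 min its electrophile read 3.2%, less than target at 60.7%, so the later fall can be read as a first-order decay. From there to 12.0 min target fell to 37.8%, which gives 0.0789 min⁻¹. This is the fade constant, a first-order constant read from those two readings of the north-west run, taken after electrophile had fallen to 3.2%.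

Its half-life is 8.78 min, shorter than the 25 min asked. So I expected Saturday's to end well past its best. I treated Saturday's as the north-west run and carried that last reading forward to the end, which gave 2.71 mM.

The forecast gave 0.8 mM, 2.3 mM, 3.5 mM and 2.45 mM, a course that rises, then falls. Its last value stood below mine. It said: “Saturday extrapolates from 37.8% at 12 min to about 12%.”

The flasks gave 1.26 mM, 3.10 mM, 4.50 mM and 3.94 mM, a course that rises, then falls.

    electrophile + protic impurity → quenched substrate (k = 13.9 M⁻¹ min⁻¹)
    nucleophile + acid set free ⇌ protonated nucleophile, settled at all times (K = 575 M⁻¹)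
    target → over-reaction product (k = 0.0521 min⁻¹)
    electrophile + nucleophile → acid set free + target (k = 5.21 M⁻¹ min⁻¹)
    target ⇌ isomer of the product (K = 0.980, k = 0.0514 min⁻¹)

Saturday's ended above my 2.71 mM. In Saturday's, the isomer of the product stood at 24.7% at 12.5 min and 25.0% at 25.0 min, while target fell from 37.3% to 19.7% of the electrophile charged. Reckoned with the fade constant, that 37.3% came to 13.9%. For Friday's the same reckoning took 36.8% to 13.7%, but that flask held 22.5%, and its electrophile went from 13.9% to 4.04%.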